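The numbers in the tables come from a simulation from invented constants; noise was put on by code.

Does feeding one reagent slowly cost product against charging everything at the start, and how much?

| flask | starting material | partner | remark | time |
|---|---|---|---|---|
| violet | 0.20 M | 0.36 M | run made earlier |  |
| teal | 0.13 M | 0.36 M | run made earlier |  |
| amber | 0.30 M | 0.36 M | run made earlier |  |
| west | 0.20 M | 0.360 M (fed, over 30 min) | all else is in the flask from the start; the feed brings no volume worth counting | 50 min |
| east | 0.20 M | 0.360 M | everything together at the start | 50 min |
| north-west | 0.20 M (fed, over 30 min) | 0.360 M | all else is in the flask from the start; the feed brings no volume worth counting | 50 min |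

- violet (time / min: product / %, starting material / %): 4.00: 4.4, 95.5; 10.0: 13.5, 86.7; 20.0: 33.2, 66.3; 30.0: 54.4, 45.1
- teal (time / min: product / %, starting material / %): 4.00: 3.6, 96.2; 10.0: 11.8, 89.1; 20.0: 26.5, 73.2; 30.0: 44.5, 55.3
- amber (time / min: product / %, starting material / %): 2.50: 2.2, 97.2; 6.00: 8.3, 91.6; 12.0: 21.0, 78.8; 30.0: 63.7, 36.2

(scatter of a reading: 0.3 percentage points)

- the analysis behind the earlier runs scatters by 0.3 percentage points, standard deviation
- a reading or a percentage of product counts all its forms, free or not

1. the best flask by amount of product, in percent of the starting material charged; "all alike" if 1.5 percentage points covers them all (west / east / north-west / all alike)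
2. amount of product at the end, in percent of the starting material charged, west
3. amount of product at the end, in percent of the starting material charged, east
4. amount of product at the end, in percent of the starting material charged, north-west

In the violet run, which has the charges of east, the rate divided by starting material and partner rises with product: this is autocatalysis. A seed (the value at zero product) and a gain (its rise per unit of product) describe it. We carry their ratio, the crossover amount, seed over gain: the product at which the accelerated path equals the plain one.

Which numbers must be known well? Call the crossover time the time the plain path needs to make that amount with everything charged. It equals one over gain times both charges, so the seed cancels. A fed flask needs the square root of twice the feed time times that crossover time, or, if it crosses after the feed ends, the crossover time plus half the feed time. The lag is then 15.0 min. With a crossover time of a quarter of the feed time it is 13.7 min. Between a crossover time of a quarter and of half the feed time the lag moves by 1.29 min, so the gain need not be known closely.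

Now the numbers. The violet readings, with scatter 0.3 percentage points on an early rise of 9.1 points, give rate constants of 0.0487 /M/min early and 0.140 /M/min late. Hence a gain of 1.31 /M²/min, a seed of 0.0253 /M/min and a crossover amount, seed over gain, of 0.0193 M. The crossover time is 10.6 min, the fed crossing 25.3 min, the lag 14.6 min. Extending the last violet slope, we expect west and north-west near 65.8%, with east ahead.

The forecast gave 62% for west, 80.5% for east and 61% for north-west, best east, on the ground that “The rate accelerates as product forms”.

The flasks give 63.2% for west, 81.9% for east and 62.9% for north-west.

    starting material + partner + by-product → product + 2 by-product (k = 0.0220 /M²/s)
    starting material + partner → product + by-product (k = 4.20 × 10⁻⁴ /M/s)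
    crystals ⇌ product, rate k3*(cs3 - [product]) while solid is left; crystals form when [product] > cs3 (solubility = 30.0 mM, k = 0.0430 /s)

In north-west, half of the plain path's turnover was done by 27.3 min and half of the accelerated path's by 37.0 min. At 50.0 min its by-product stood at 0.126 M, matching 0.126 M of product with crystals counted in, or 6.53 crossovers, and the accelerated path ran 6.6 times the plain one. A further flask, like north-west but with 0.050 M of starting material, has a crossing reckoned at 57.5 min. It ended with by-product 0.0180 M, below the crossover of 0.0193 M, and product 36.0%.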